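**Plan**
1. Retrosynthesis: cut the aryl N–C(quinone) bond (aryl amine + methoxy-quinone); in each half cut the C9–C11 benzylic bond and take the C8 methyl back to C8=O; reset C10 through a C9=C10 enone; finally open ring B at C5–C6.
2. Enabling feature: C5 is a quaternary carbon allylic to the C3=C4 bond of ring A and C8 can stand at ketone level, so C3=C4–C5–C6–C7–C8(=O) is a δ,ε-unsaturated ketone, the retron of an oxy-Cope shift in which C5–C6 forms while a temporary C3–C8 bridge bond breaks.
3. Forward: 2-methylcyclohexenone → 2,3-dimethylcyclohexa-1,3-diene (ring A); an asymmetric Diels–Alder reaction adds the C8–C9 bridge; vinyl addition; anionic oxy-Cope closes ring B and delivers the Δ3 olefin; dehydrogenation gives the common C9=C10 enone 13.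
4. Divergence and union: 13 is reduced once and the trans-fused enolate is kept as silyl enol ether 19, which is C9-benzylated with two benzyl bromides; each ketone is methylenated and hydrogenated; one arene becomes the hydroxy-methoxy-quinone, the other the 3-amino-β-resorcylate; the amine displaces the quinone methoxy group.
5. Stereochemistry: only the Diels–Alder bridgehead (future C10) is set by catalysis; the [3,3] shift relays it to quaternary C5 (cis); C10 is then planarised and reset trans in the dissolving-metal reduction; quaternary C9 is set in each benzylation anti to the C5 methyl; C8 follows by hydrogenation from the α-face.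

Key step: step 6

Remarks on the chemistry
- Decalin carbons carry avarane numbers (ring A = C1–C5, C10; ring B = C5–C10; C11 = benzylic CH2). Av = [(1R,2S,4aS,8aS)-1,2,4a,5-tetramethyl-1,2,3,4,4a,7,8,8a-octahydronaphthalen-1-yl]methyl.
- Assumption: the L-phenylalanine-derived catalyst of step 3 shows the facial sense recalled for cyclohexa-1,3-diene/acrolein; if not, its (5R) enantiomer is used.
- The configurations at C9 in 6–11 and at the formyl-bearing carbon of 6 are inconsequential; both centres are planarised later.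
- The enolate released from 19 is matched to each electrophile. The hindered, doubly ortho-substituted bromide 17 meets the more nucleophilic ammonium enolate. The readily ionised 2,4-dialkoxybenzyl bromide 29 meets the potassium enolate, whose tighter ion pair should favour C- over O-benzylation.

**Step 1**
Reactants: 1 2-methylcyclohex-2-en-1-one
Product: 3 6-methylcyclohexa-1,5-dien-1-yl trifluoromethanesulfonate, via lithium cross-conjugated dienolate 2 (not isolated)
Conditions: LiN(i-Pr)2, THF, −78 °C; PhNTf2, −78 → 0 °C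
Reagents that add atoms: N-phenylbis(trifluoromethanesulfonimide) (O=S(=O)(N(c1ccccc1)S(=O)(=O)C(F)(F)F)C(F)(F)F)
Why: Kinetic α′-deprotonation of the enone gives the cross-conjugated dienolate, which is O-sulfonylated (enol triflate formation) to the 2-triflyloxy-1,3-diene.

**Step 2**
Reactants: 3 6-methylcyclohexa-1,5-dien-1-yl trifluoromethanesulfonate
Product: 4 2,3-dimethylcyclohexa-1,3-diene
Conditions: MeMgBr, Fe(acac)3 (5 mol %), THF/NMP, −30 → 0 °C
Reagents that add atoms: methylmagnesium bromide (C[Mg]Br)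
Why: Iron-catalysed cross-coupling of an alkenyl triflate with a methyl Grignard reagent replaces OTf by CH3 without moving the double bonds, giving the mirror-symmetric diene that is ring A.

**Step 3**
Reactants: 4 2,3-dimethylcyclohexa-1,3-diene; 5 (E)-but-2-enal
Product: 6 (1S,2R,3S,4R)-3,5,6-trimethylbicyclo[2.2.2]oct-5-ene-2-carbaldehyde (CHO endo, 3-methyl trans to it)
Conditions: (5S)-5-benzyl-2,2,3-trimethylimidazolidin-4-one hydrochloride (20 mol %), MeCN/H2O 95:5, rt
Reagents that add atoms: none
Why: Iminium-catalysed asymmetric Diels–Alder reaction; the symmetric diene allows one regioisomer only, and the (E)-iminium ion should react through the endo transition state on the face not shielded by the benzyl group, which fixes the bridgehead carbon (future C10).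

**Step 4**
Reactants: 6 (1S,2R,3S,4R)-3,5,6-trimethylbicyclo[2.2.2]oct-5-ene-2-carbaldehyde
Product: 7 (1R,3S,4R)-3,5,6-trimethylbicyclo[2.2.2]oct-5-en-2-one
Conditions: O2 (1 atm), Cu(OAc)2 (10 mol %), 2,2′-bipyridine (10 mol %), DABCO, DMF, 40 °C
Reagents that add atoms: dioxygen (O=O)
Why: Copper-catalysed aerobic oxidative deformylation of an α-branched aldehyde (α-hydroperoxy aldehyde, then loss of formic acid) turns the formyl-bearing carbon into the ketone carbon C8.

**Step 5**
Reactants: 7 (1R,3S,4R)-3,5,6-trimethylbicyclo[2.2.2]oct-5-en-2-one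
Product: 8 (1R,2S,3S,4R)-2-ethenyl-3,5,6-trimethylbicyclo[2.2.2]oct-5-en-2-ol (vinyl syn to the C5=C6 bridge)
Conditions: CH2=CHMgBr, CeCl3, THF, −78 → 0 °C; aq. NH4Cl
Reagents that add atoms: vinylmagnesium bromide (C=C[Mg]Br)
Why: Organocerium 1,2-addition suppresses enolisation and should occur from the etheno-bridge face, which is less hindered than the ethano-bridge face that also carries the C3 methyl, so the vinyl group ends syn to the alkene as the rearrangement requires.

**Step 6**
Reactants: 8 (1R,2S,3S,4R)-2-ethenyl-3,5,6-trimethylbicyclo[2.2.2]oct-5-en-2-ol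
Product: 11 (1S,4aS,8aR)-1,4a,5-trimethyl-3,4,4a,7,8,8a-hexahydronaphthalen-2(1H)-one (cis-fused), via potassium alkoxide 9 (not isolated), via potassium enolate 10 (not isolated)
Conditions: KH, 18-crown-6, THF, 0 → 50 °C; then aq. NH4Cl, 0 °C
Reagents that add atoms: none
Why: Deprotonation gives alkoxide 9, whose oxyanion weakens the adjacent carbinol–bridgehead σ bond (C8–C3) and triggers an anion-accelerated [3,3]-sigmatropic oxy-Cope shift in which the vinyl terminus (C6) bonds to the methyl-bearing alkene carbon C5 while C3–C8 breaks, leaving the C3=C4 olefin and enolate 10. The closest known reaction type is the anionic oxy-Cope rearrangement of 2-vinylbicyclo[2.2.2]oct-5-en-2-ols to cis-fused octalones, a type that tolerates a methyl group on the bond-forming alkene carbon, which then becomes an angular quaternary centre. Ring B is closed not by attack of a chain end on a ring but by sigmatropic reorganisation of the bicyclo[2.2.2]octene into the bicyclo[4.4.0]decene through the boat-like six-centre transition state that the cage enforces. The new quaternary stereocentre C5 is controlled by the bridgehead C10 set in step 3, because the vinyl group is held over one face of the C4=C5 bridge only, so the shift is suprafacial, stereospecific and necessarily cis-fusing. The step needs the vinyl group syn to the alkene bridge, secured by the face selectivity of step 5, and a [3,3] shift in preference to fragmentation or [1,3] shift, which the crown-ether-separated potassium alkoxide and the rigid 1,5-diene geometry should favour. Protonation of 10 at C7 on work-up then gives ketone 11, C9 being untouched.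

**Step 7**
Reactants: 11 (1S,4aS,8aR)-1,4a,5-trimethyl-3,4,4a,7,8,8a-hexahydronaphthalen-2(1H)-one
Product: 12 trimethyl{[(4aS,8aS)-1,4a,5-trimethyl-3,4,4a,7,8,8a-hexahydronaphthalen-2-yl]oxy}silane (cis-fused, C8=C9 enol ether)
Conditions: TMSCl, NaI, Et3N, MeCN, rt
Reagents that add atoms: chlorotrimethylsilane (C[Si](C)(C)Cl)
Why: Equilibrating silylation with iodotrimethylsilane formed in the flask should give the thermodynamic, more substituted silyl enol ether toward C9 and not toward C7.

**Step 8**
Reactants: 12 trimethyl{[(4aS,8aS)-1,4a,5-trimethyl-3,4,4a,7,8,8a-hexahydronaphthalen-2-yl]oxy}silane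
Product: 13 (4aR)-1,4a,5-trimethyl-4,4a,7,8-tetrahydronaphthalen-2(3H)-one
Conditions: Pd(OAc)2 (1.05 equiv), MeCN, rt
Reagents that add atoms: none
Why: Saegusa–Ito oxidation; palladation at C9 and β-hydride elimination of H-10 should give the tetrasubstituted conjugated enone, which erases the cis C10 centre and leaves C5 as the only stereocentre.

**Step 9**
Reactants: 14 1,2,4,5-tetramethoxybenzene
Product: 16 (2,3,5,6-tetramethoxyphenyl)methanol, via aryllithium 15 (not isolated)
Conditions: n-BuLi, THF, 0 °C; (CH2O)n, 0 °C → rt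
Reagents that add atoms: formaldehyde, as paraformaldehyde (C=O)
Why: Directed ortho-lithiation between two methoxy groups followed by hydroxymethylation of the aryllithium with formaldehyde.

**Step 10**
Reactants: 16 (2,3,5,6-tetramethoxyphenyl)methanol
Product: 17 3-(bromomethyl)-1,2,4,5-tetramethoxybenzene
Conditions: PBr3, Et2O, 0 °C
Reagents that add atoms: phosphorus tribromide (BrP(Br)Br)
Why: Standard conversion of an electron-rich benzylic alcohol into the benzylic bromide.

**Step 11**
Reactants: 13 (4aR)-1,4a,5-trimethyl-4,4a,7,8-tetrahydronaphthalen-2(3H)-one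
Product: 19 trimethyl{[(4aS,8aR)-1,4a,5-trimethyl-3,4,4a,7,8,8a-hexahydronaphthalen-2-yl]oxy}silane (trans-fused, C8=C9 enol ether), via lithium enolate 18 (not isolated)
Conditions: Li (2.1 equiv), NH3(l)/THF, t-BuOH (1.0 equiv), −78 °C; NH3 evaporated; TMSCl, Et3N, THF, −78 → 0 °C; cold aq. NaHCO3
Reagents that add atoms: chlorotrimethylsilane (C[Si](C)(C)Cl)
Why: Dissolving-metal (Birch-type) reduction of the enone, in which the β-carbanion at C10 is protonated axially to give the trans-fused lithium enolate; O-silylation (Stork-type enolate trapping) then freezes both the ring fusion and the C8=C9 regiochemistry in one storable enol ether that serves both halves.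

**Step 12**
Reactants: 19 trimethyl{[(4aS,8aR)-1,4a,5-trimethyl-3,4,4a,7,8,8a-hexahydronaphthalen-2-yl]oxy}silane; 17 3-(bromomethyl)-1,2,4,5-tetramethoxybenzene
Product: 21 (1S,4aS,8aR)-1,4a,5-trimethyl-1-[(2,3,5,6-tetramethoxyphenyl)methyl]-3,4,4a,7,8,8a-hexahydronaphthalen-2(1H)-one (trans-fused), via benzyltrimethylammonium enolate 20 (not isolated)
Conditions: anhydrous BnMe3NF (1.2 equiv), 4 Å molecular sieves, THF, 0 °C → rt
Reagents that add atoms: none
Why: Fluoride attacks silicon and releases the regiodefined ammonium enolate (fluoride-promoted regiospecific alkylation of a silyl enol ether), which is nucleophilic enough for the hindered bromide; benzylation at C9 occurs anti to the axial C5 methyl, so the quaternary centre is set by substrate control.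

**Step 13**
Reactants: 21 (1S,4aS,8aR)-1,4a,5-trimethyl-1-[(2,3,5,6-tetramethoxyphenyl)methyl]-3,4,4a,7,8,8a-hexahydronaphthalen-2(1H)-one
Product: 22 1,2,4,5-tetramethoxy-3-{[(1S,4aS,8aS)-1,4a,5-trimethyl-2-methylidene-1,2,3,4,4a,7,8,8a-octahydronaphthalen-1-yl]methyl}benzene
Conditions: Ph3PCH3Br, KOtBu, toluene, 90 °C
Reagents that add atoms: methyltriphenylphosphonium bromide, as its ylide (C[P+](c1ccccc1)(c1ccccc1)c1ccccc1.[Br-])
Why: Wittig methylenation of the hindered, non-enolisable-at-C9 ketone brings in the C8 methyl carbon.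

**Step 14**
Reactants: 22 1,2,4,5-tetramethoxy-3-{[(1S,4aS,8aS)-1,4a,5-trimethyl-2-methylidene-1,2,3,4,4a,7,8,8a-octahydronaphthalen-1-yl]methyl}benzene
Product: 23 1,2,4,5-tetramethoxy-3-Av-benzene
Conditions: H2 (1 atm), RhCl(PPh3)3 (10 mol %), benzene, rt
Reagents that add atoms: none
Why: Homogeneous hydrogenation should reduce the 1,1-disubstituted exocyclic alkene and spare the hindered trisubstituted C3=C4 bond, with hydrogen delivered to the α-face opposite the axial methyls on C5 and C9, giving the equatorial 8β-methyl.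

**Step 15**
Reactants: 23 1,2,4,5-tetramethoxy-3-Av-benzene
Product: 24 2,5-dimethoxy-3-Av-cyclohexa-2,5-diene-1,4-dione
Conditions: (NH4)2Ce(NO3)6, MeCN/H2O, 0 °C
Reagents that add atoms: water (O)
Why: Oxidative demethylation of a para-dimethoxyarene to the para-quinone, fast at 0 °C and compatible with the isolated trisubstituted alkene.

**Step 16**
Reactants: 24 2,5-dimethoxy-3-Av-cyclohexa-2,5-diene-1,4-dione
Product: 25 2-hydroxy-5-methoxy-3-Av-cyclohexa-2,5-diene-1,4-dione
Conditions: KOH, MeOH/H2O, rt; then 1 M HCl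
Reagents that add atoms: potassium hydroxide ([K+].[OH-])
Why: Addition–elimination hydrolysis of one vinylogous ester, expected by analogy with the ilimaquinone series to occur at the methoxy group flanked by the alkyl substituent, which is twisted out of conjugation and therefore the more electrophilic.

**Step 17**
Reactants: 26 5-bromo-2,4-dihydroxybenzaldehyde
Product: 27 5-bromo-2,4-bis(methoxymethoxy)benzaldehyde
Conditions: MOMCl, i-Pr2NEt, CH2Cl2, 0 °C → rt
Reagents that add atoms: chloromethyl methyl ether (COCCl)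
Why: Acetal protection of both phenols with a group that survives enolates, ylides and organolithiums and is removed by mild acid.

**Step 18**
Reactants: 27 5-bromo-2,4-bis(methoxymethoxy)benzaldehyde
Product: 28 [5-bromo-2,4-bis(methoxymethoxy)phenyl]methanol
Conditions: NaBH4, MeOH, 0 °C
Reagents that add atoms: none
Why: Chemoselective hydride reduction of the aldehyde to the benzylic alcohol.

**Step 19**
Reactants: 28 [5-bromo-2,4-bis(methoxymethoxy)phenyl]methanol
Product: 29 1-bromo-5-(bromomethyl)-2,4-bis(methoxymethoxy)benzene (used at once)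
Conditions: CBr4, PPh3, CH2Cl2, 0 °C
Reagents that add atoms: carbon tetrabromide (BrC(Br)(Br)Br)
Why: Appel bromination under neutral conditions keeps the acid-labile acetals intact.

**Step 20**
Reactants: 19 trimethyl{[(4aS,8aR)-1,4a,5-trimethyl-3,4,4a,7,8,8a-hexahydronaphthalen-2-yl]oxy}silane; 29 1-bromo-5-(bromomethyl)-2,4-bis(methoxymethoxy)benzene
Product: 31 (1S,4aS,8aR)-1-{[5-bromo-2,4-bis(methoxymethoxy)phenyl]methyl}-1,4a,5-trimethyl-3,4,4a,7,8,8a-hexahydronaphthalen-2(1H)-one (trans-fused), via potassium enolate 30 (not isolated)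
Conditions: KOtBu (1.0 equiv), THF, −20 °C; 29 in THF, −78 → 0 °C
Reagents that add atoms: none
Why: tert-Butoxide cleaves the O–Si bond to give the regiodefined potassium enolate (alkoxide-mediated enolate generation from a silyl enol ether), which is C-benzylated by the highly reactive bromide anti to the axial C5 methyl, setting quaternary C9; no reducing metal meets the aryl bromide and no acid meets the acetals.

**Step 21**
Reactants: 31 (1S,4aS,8aR)-1-{[5-bromo-2,4-bis(methoxymethoxy)phenyl]methyl}-1,4a,5-trimethyl-3,4,4a,7,8,8a-hexahydronaphthalen-2(1H)-one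
Product: 32 1-bromo-2,4-bis(methoxymethoxy)-5-{[(1S,4aS,8aS)-1,4a,5-trimethyl-2-methylidene-1,2,3,4,4a,7,8,8a-octahydronaphthalen-1-yl]methyl}benzene
Conditions: Ph3PCH3Br, KOtBu, toluene, 90 °C
Reagents that add atoms: methyltriphenylphosphonium bromide, as its ylide (C[P+](c1ccccc1)(c1ccccc1)c1ccccc1.[Br-])
Why: Wittig methylenation of the C8 ketone; aryl bromide and acetals are inert to the ylide.

**Step 22**
Reactants: 32 1-bromo-2,4-bis(methoxymethoxy)-5-{[(1S,4aS,8aS)-1,4a,5-trimethyl-2-methylidene-1,2,3,4,4a,7,8,8a-octahydronaphthalen-1-yl]methyl}benzene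
Product: 33 1-bromo-2,4-bis(methoxymethoxy)-5-Av-benzene
Conditions: H2 (1 atm), RhCl(PPh3)3 (10 mol %), benzene, rt
Reagents that add atoms: none
Why: Chemoselective homogeneous hydrogenation of the exocyclic alkene from the α-face, as in step 14, sets the 8β-methyl and leaves the C3=C4 bond and the C–Br bond alone.

**Step 23**
Reactants: 33 1-bromo-2,4-bis(methoxymethoxy)-5-Av-benzene
Product: 35 methyl 2,4-bis(methoxymethoxy)-5-Av-benzoate, via aryllithium 34 (not isolated)
Conditions: t-BuLi (2.1 equiv), THF, −78 °C; ClCO2Me, −78 → 0 °C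
Reagents that add atoms: methyl chloroformate (COC(=O)Cl)
Why: Bromine–lithium exchange gives an aryllithium stabilised by the ortho acetal oxygen, which is acylated by the chloroformate to the methyl ester.

**Step 24**
Reactants: 35 methyl 2,4-bis(methoxymethoxy)-5-Av-benzoate
Product: 36 methyl 2,4-dihydroxy-5-Av-benzoate
Conditions: 3 M aq. HCl, MeOH, 45 °C
Reagents that add atoms: none
Why: Acid-catalysed acetal exchange removes both methoxymethyl groups; the methyl ester is stable in methanol and the Δ3 olefin is the thermodynamic alkene isomer and should not migrate.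

**Step 25**
Reactants: 36 methyl 2,4-dihydroxy-5-Av-benzoate
Product: 37 methyl 2,4-dihydroxy-3-[(E)-phenyldiazenyl]-5-Av-benzoate
Conditions: PhN2BF4, NaHCO3, THF/H2O, 0 °C
Reagents that add atoms: benzenediazonium tetrafluoroborate (N#[N+]c1ccccc1.F[B-](F)(F)F)
Why: Azo coupling of the phenoxide at the only free activated position, C3 between the two hydroxyl groups, brings in nitrogen with an electrophile that does not touch the alkene.

**Step 26**
Reactants: 37 methyl 2,4-dihydroxy-3-[(E)-phenyldiazenyl]-5-Av-benzoate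
Product: 38 methyl 3-amino-2,4-dihydroxy-5-Av-benzoate (used at once)
Conditions: Na2S2O4, EtOH/H2O, 50 °C, argon
Reagents that add atoms: none
Why: Dithionite reductively cleaves the N=N bond to the aryl amine and aniline without affecting ester or alkene.

**Step 27**
Reactants: 38 methyl 3-amino-2,4-dihydroxy-5-Av-benzoate; 25 2-hydroxy-5-methoxy-3-Av-cyclohexa-2,5-diene-1,4-dione
Product: 39 nakijiquinone F
Conditions: EtOH, NaHCO3 (0.2 equiv), 50 °C, argon; dilute HCl on work-up
Reagents that add atoms: none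
Why: Conjugate addition–elimination of the aryl amine at C5 of the quinone replaces the only leaving group (methoxy), turning the vinylogous ester into the vinylogous amide as in the amine exchange of ilimaquinone-type quinones.

**Compound list**
1 | 2-methylcyclohex-2-en-1-one | CC1=CCCCC1=O | starting material
2 | lithium 6-methylcyclohexa-1,5-dien-1-olate | [Li+].[O-]C1=CCCC=C1C | intermediate (not isolated)
3 | 6-methylcyclohexa-1,5-dien-1-yl trifluoromethanesulfonate | CC1=CCCC=C1OS(=O)(=O)C(F)(F)F | intermediate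
4 | 2,3-dimethylcyclohexa-1,3-diene | CC1=CCCC=C1C | intermediate
5 | (E)-but-2-enal | C/C=C/C=O | starting material
6 | (1S,2R,3S,4R)-3,5,6-trimethylbicyclo[2.2.2]oct-5-ene-2-carbaldehyde | O=C[C@@H]1[C@@H](C)[C@H]2CC[C@@H]1C(C)=C2C | intermediate
7 | (1R,3S,4R)-3,5,6-trimethylbicyclo[2.2.2]oct-5-en-2-one | O=C1[C@@H](C)[C@H]2CC[C@@H]1C(C)=C2C | intermediate
8 | (1R,2S,3S,4R)-2-ethenyl-3,5,6-trimethylbicyclo[2.2.2]oct-5-en-2-ol | C=C[C@]1(O)[C@@H](C)[C@H]2CC[C@@H]1C(C)=C2C | intermediate
9 | potassium alkoxide of 8 | C=C[C@]1([O-])[C@@H](C)[C@H]2CC[C@@H]1C(C)=C2C.[K+] | intermediate (not isolated)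
10 | potassium (1S,4aS,8aR)-1,4a,5-trimethyl-1,4,4a,7,8,8a-hexahydronaphthalen-2-olate (C7=C8 enolate, cis-fused) | [K+].[O-]C1=CC[C@]2(C)C(C)=CCC[C@@H]2[C@@H]1C | intermediate (not isolated)
11 | (1S,4aS,8aR)-1,4a,5-trimethyl-3,4,4a,7,8,8a-hexahydronaphthalen-2(1H)-one (cis-fused) | O=C1CC[C@]2(C)C(C)=CCC[C@@H]2[C@@H]1C | intermediate
12 | trimethyl{[(4aS,8aS)-1,4a,5-trimethyl-3,4,4a,7,8,8a-hexahydronaphthalen-2-yl]oxy}silane (cis-fused) | C[Si](C)(C)OC1=C(C)[C@H]2CCC=C(C)[C@@]2(C)CC1 | intermediate
13 | (4aR)-1,4a,5-trimethyl-4,4a,7,8-tetrahydronaphthalen-2(3H)-one | O=C1CC[C@]2(C)C(C)=CCCC2=C1C | intermediate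
14 | 1,2,4,5-tetramethoxybenzene | COc1cc(OC)c(OC)cc1OC | starting material
15 | (2,3,5,6-tetramethoxyphenyl)lithium | COc1cc(OC)c(OC)c([Li])c1OC | intermediate (not isolated)
16 | (2,3,5,6-tetramethoxyphenyl)methanol | COc1cc(OC)c(OC)c(CO)c1OC | intermediate
17 | 3-(bromomethyl)-1,2,4,5-tetramethoxybenzene | COc1cc(OC)c(OC)c(CBr)c1OC | intermediate
18 | lithium (4aS,8aR)-1,4a,5-trimethyl-3,4,4a,7,8,8a-hexahydronaphthalen-2-olate (C8=C9 enolate, trans-fused) | [Li+].[O-]C1=C(C)[C@@H]2CCC=C(C)[C@@]2(C)CC1 | intermediate (not isolated)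
19 | trimethyl{[(4aS,8aR)-1,4a,5-trimethyl-3,4,4a,7,8,8a-hexahydronaphthalen-2-yl]oxy}silane (trans-fused) | C[Si](C)(C)OC1=C(C)[C@@H]2CCC=C(C)[C@@]2(C)CC1 | intermediate
20 | benzyltrimethylammonium (4aS,8aR)-1,4a,5-trimethyl-3,4,4a,7,8,8a-hexahydronaphthalen-2-olate (C8=C9 enolate, trans-fused) | C[N+](C)(C)Cc1ccccc1.[O-]C1=C(C)[C@@H]2CCC=C(C)[C@@]2(C)CC1 | intermediate (not isolated)
21 | (1S,4aS,8aR)-1,4a,5-trimethyl-1-[(2,3,5,6-tetramethoxyphenyl)methyl]-3,4,4a,7,8,8a-hexahydronaphthalen-2(1H)-one | COc1cc(OC)c(OC)c(C[C@]2(C)C(=O)CC[C@]3(C)C(C)=CCC[C@@H]23)c1OC | intermediate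
22 | 1,2,4,5-tetramethoxy-3-{[(1S,4aS,8aS)-1,4a,5-trimethyl-2-methylidene-1,2,3,4,4a,7,8,8a-octahydronaphthalen-1-yl]methyl}benzene | COc1cc(OC)c(OC)c(C[C@]2(C)C(=C)CC[C@]3(C)C(C)=CCC[C@@H]23)c1OC | intermediate
23 | 1,2,4,5-tetramethoxy-3-Av-benzene | COc1cc(OC)c(OC)c(C[C@]2(C)[C@@H](C)CC[C@]3(C)C(C)=CCC[C@@H]23)c1OC | intermediate
24 | 2,5-dimethoxy-3-Av-cyclohexa-2,5-diene-1,4-dione | COC1=CC(=O)C(OC)=C(C[C@]2(C)[C@@H](C)CC[C@]3(C)C(C)=CCC[C@@H]23)C1=O | intermediate
25 | 2-hydroxy-5-methoxy-3-Av-cyclohexa-2,5-diene-1,4-dione | COC1=CC(=O)C(O)=C(C[C@]2(C)[C@@H](C)CC[C@]3(C)C(C)=CCC[C@@H]23)C1=O | intermediate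
26 | 5-bromo-2,4-dihydroxybenzaldehyde | O=Cc1cc(Br)c(O)cc1O | starting material
27 | 5-bromo-2,4-bis(methoxymethoxy)benzaldehyde | O=Cc1cc(Br)c(OCOC)cc1OCOC | intermediate
28 | [5-bromo-2,4-bis(methoxymethoxy)phenyl]methanol | OCc1cc(Br)c(OCOC)cc1OCOC | intermediate
29 | 1-bromo-5-(bromomethyl)-2,4-bis(methoxymethoxy)benzene | BrCc1cc(Br)c(OCOC)cc1OCOC | intermediate
30 | potassium (4aS,8aR)-1,4a,5-trimethyl-3,4,4a,7,8,8a-hexahydronaphthalen-2-olate (C8=C9 enolate, trans-fused) | [K+].[O-]C1=C(C)[C@@H]2CCC=C(C)[C@@]2(C)CC1 | intermediate (not isolated)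
31 | (1S,4aS,8aR)-1-{[5-bromo-2,4-bis(methoxymethoxy)phenyl]methyl}-1,4a,5-trimethyl-3,4,4a,7,8,8a-hexahydronaphthalen-2(1H)-one | COCOc1cc(OCOC)c(C[C@]2(C)C(=O)CC[C@]3(C)C(C)=CCC[C@@H]23)cc1Br | intermediate
32 | 1-bromo-2,4-bis(methoxymethoxy)-5-{[(1S,4aS,8aS)-1,4a,5-trimethyl-2-methylidene-1,2,3,4,4a,7,8,8a-octahydronaphthalen-1-yl]methyl}benzene | COCOc1cc(OCOC)c(C[C@]2(C)C(=C)CC[C@]3(C)C(C)=CCC[C@@H]23)cc1Br | intermediate
33 | 1-bromo-2,4-bis(methoxymethoxy)-5-Av-benzene | COCOc1cc(OCOC)c(C[C@]2(C)[C@@H](C)CC[C@]3(C)C(C)=CCC[C@@H]23)cc1Br | intermediate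
34 | [2,4-bis(methoxymethoxy)-5-Av-phenyl]lithium | COCOc1cc(OCOC)c(C[C@]2(C)[C@@H](C)CC[C@]3(C)C(C)=CCC[C@@H]23)cc1[Li] | intermediate (not isolated)
35 | methyl 2,4-bis(methoxymethoxy)-5-Av-benzoate | COCOc1cc(OCOC)c(C[C@]2(C)[C@@H](C)CC[C@]3(C)C(C)=CCC[C@@H]23)cc1C(=O)OC | intermediate
36 | methyl 2,4-dihydroxy-5-Av-benzoate | COC(=O)c1cc(C[C@]2(C)[C@@H](C)CC[C@]3(C)C(C)=CCC[C@@H]23)c(O)cc1O | intermediate
37 | methyl 2,4-dihydroxy-3-[(E)-phenyldiazenyl]-5-Av-benzoate | COC(=O)c1cc(C[C@]2(C)[C@@H](C)CC[C@]3(C)C(C)=CCC[C@@H]23)c(O)c(/N=N/c2ccccc2)c1O | intermediate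
38 | methyl 3-amino-2,4-dihydroxy-5-Av-benzoate | COC(=O)c1cc(C[C@]2(C)[C@@H](C)CC[C@]3(C)C(C)=CCC[C@@H]23)c(O)c(N)c1O | intermediate
39 | nakijiquinone F | COC(=O)c1cc(C[C@]2(C)[C@@H](C)CC[C@]3(C)C(C)=CCC[C@@H]23)c(O)c(NC2=CC(=O)C(O)=C(C[C@]3(C)[C@@H](C)CC[C@]4(C)C(C)=CCC[C@@H]34)C2=O)c1O | target

**Totals and risks**
Total step count: 27. Longest linear sequence: 17 steps (steps 1–8, step 11, then steps 20–27).

Step 3. What may go wrong: the β-substituted iminium ion may add too slowly to a cyclohexadiene, so that the uncatalysed background reaction erodes the enantiomeric purity on which every later stereocentre depends. Fallback, from 4 back to 6: the diene is combined with commercial 3-[(E)-but-2-enoyl]-1,3-oxazolidin-2-one under Cu(OTf)2 and (R,R)-2,2′-isopropylidenebis(4-tert-butyl-2-oxazoline) in CH2Cl2 (ligand antipode chosen for the same bridgehead sense). Two-point binding of the imide gives a more reactive and more ordered dienophile and should deliver the endo imide 3-{[(1S,2R,3S,4R)-3,5,6-trimethylbicyclo[2.2.2]oct-5-en-2-yl]carbonyl}-1,3-oxazolidin-2-one F1. LiBH4 in wet THF cleaves the imide to [(1S,2R,3S,4R)-3,5,6-trimethylbicyclo[2.2.2]oct-5-en-2-yl]methanol F2, and Dess–Martin periodinane oxidises it to aldehyde 6.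

Step 8. What may go wrong: palladation of the tetrasubstituted enol ether may be slow, or β-hydride elimination may go toward the C9 methyl instead of H-10. Fallback, from 12 back to 13: PhSeCl in CH2Cl2 at −78 °C should add to the convex face of the cis-fused enol ether to give the cis-fused 1,4a,5-trimethyl-1-(phenylselanyl)-3,4,4a,7,8,8a-hexahydronaphthalen-2(1H)-one F3, with selenium cis to H-8a. Oxidation with H2O2/pyridine at 0 °C then lets the selenoxide eliminate syn toward that hydrogen, giving 13.

Step 27. What may go wrong: the hydroxyquinone is largely ionised (vinylogous carboxylate) and the hindered, easily oxidised aryl amine is a weak nucleophile, so substitution may be slow and outrun by redox side reactions between amine and quinone. Fallback, from 24 and 38 to 39: the amine is condensed with the neutral, more electrophilic dimethoxyquinone 24 (EtOH, 50 °C, argon). Attack at the unhindered C5 methoxy carbon should give methyl 2,4-dihydroxy-3-[(5-methoxy-3,6-dioxo-4-Av-cyclohexa-1,4-dien-1-yl)amino]-5-Av-benzoate F4. The remaining vinylogous methyl ester is then hydrolysed with dilute aqueous HClO4 in THF at rt, conditions under which the aryl ester and the vinylogous amide should persist, to give 39.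

**Further compounds**
F1 | step 3 | 3-{[(1S,2R,3S,4R)-3,5,6-trimethylbicyclo[2.2.2]oct-5-en-2-yl]carbonyl}-1,3-oxazolidin-2-one | O=C([C@@H]1[C@@H](C)[C@H]2CC[C@@H]1C(C)=C2C)N1CCOC1=O
F2 | step 3 | [(1S,2R,3S,4R)-3,5,6-trimethylbicyclo[2.2.2]oct-5-en-2-yl]methanol | OC[C@@H]1[C@@H](C)[C@H]2CC[C@@H]1C(C)=C2C
F3 | step 8 | cis-fused 1,4a,5-trimethyl-1-(phenylselanyl)-3,4,4a,7,8,8a-hexahydronaphthalen-2(1H)-one (Se cis to H-8a) | O=C1CC[C@]2(C)C(C)=CCC[C@@H]2[C@@]1(C)[Se]c1ccccc1
F4 | step 27 | methyl 2,4-dihydroxy-3-[(5-methoxy-3,6-dioxo-4-Av-cyclohexa-1,4-dien-1-yl)amino]-5-Av-benzoate | COC(=O)c1cc(C[C@]2(C)[C@@H](C)CC[C@]3(C)C(C)=CCC[C@@H]23)c(O)c(NC2=CC(=O)C(OC)=C(C[C@]3(C)[C@@H](C)CC[C@]4(C)C(C)=CCC[C@@H]34)C2=O)c1O
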